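**Retrosynthetic overview**

1. The (5S)-dione is the flat, achiral 8-hydroxy-3-methoxy-2-methyl-5-(5-phenylpentyl)quinolin-4(1H)-one plus one H2 (the hetero-analogue of 1-naphthol → 1-tetralone). An enantioselective ruthenium-catalysed hydrogenation of the phenol ring in the last step creates C5 (S) and the C8 ketone together.
2. The hydroxyquinolone is cut by Conrad–Limpach logic (N1–C2 condensation, C4–C4a thermal ring closure) into 2-amino-4-(5-phenylpentyl)phenol and methyl 2-methoxy-3-oxobutanoate. The phenol is capped only transiently as its TMS ether during the 250 °C cyclisation.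
3. The aminophenol comes from cheap 2-amino-4-bromophenol and 5-phenylpent-1-ene by hydroboration and B-alkyl Suzuki–Miyaura coupling.
4. Ring order: benzene ring bought → pyridone ring annulated onto it → benzene ring dearomatised to the cyclohexenone ring.

Assumption: methyl 2-methoxy-3-oxobutanoate is bought as a catalogue reagent.

**Route**

Step 1
Reactants: 1 2-amino-4-bromophenol; 2 5-phenylpent-1-ene
Product: 4 2-amino-4-(5-phenylpentyl)phenol, via alkylborane 3 (not isolated)
Conditions: 2, 9-BBN (0.5 M in THF), 0 °C to rt; then 1, Pd(OAc)2 (3 mol%), SPhos (6 mol%), aq K3PO4 (3 M), THF, 65 °C, argon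
Reagents that add atoms: none
Why: B-alkyl Suzuki–Miyaura coupling, in which anti-Markovnikov hydroboration of the terminal alkene gives the primary alkylborane that cross-couples with the aryl bromide under zerovalent palladium/SPhos catalysis tolerant of free NH2 and OH; no stereocenter is formed.

Step 2
Reactants: 4 2-amino-4-(5-phenylpentyl)phenol; 5 methyl 2-methoxy-3-oxobutanoate
Product: 6 methyl (2E)-3-{[2-hydroxy-5-(5-phenylpentyl)phenyl]amino}-2-methoxybut-2-enoate
Conditions: AcOH (10 mol%), 4 Å MS, MeOH, 40 °C, N2
Reagents that add atoms: none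
Why: Enamine condensation of the aniline nitrogen with the ketone of the β-keto ester (first stage of the Conrad–Limpach quinolone synthesis), where the N–H···O=C hydrogen bond fixes the (E) geometry needed for ring closure and the mild, nearly neutral conditions avoid benzoxazole formation.

Step 3
Reactants: 6 methyl (2E)-3-{[2-hydroxy-5-(5-phenylpentyl)phenyl]amino}-2-methoxybut-2-enoate
Product: 9 8-hydroxy-3-methoxy-2-methyl-5-(5-phenylpentyl)quinolin-4(1H)-one, via silyl ether 7 (not isolated), via silyloxyquinolone 8 (not isolated)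
Conditions: HMDS (0.6 equiv), Me3SiCl (2 mol%), toluene, 80 °C; evaporate; Ph2O, 250 °C, 20 min, N2 sweep; then MeOH, cat. HCl, rt
Reagents that add atoms: none
Why: Conrad–Limpach thermal cyclisation, in which the enaminoester (phenol capped as its TMS ether so it cannot attack the enamine or ester) loses methanol at 250 °C and closes by 6π-electrocyclisation and tautomerisation onto the only free ortho carbon, next to the alkyl chain, before methanolysis on work-up returns the 8-hydroxyl.

Step 4
Reactants: 9 8-hydroxy-3-methoxy-2-methyl-5-(5-phenylpentyl)quinolin-4(1H)-one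
Product: 11 (5S)-3-methoxy-2-methyl-5-(5-phenylpentyl)-6,7-dihydroquinoline-4,8(1H,5H)-dione, via dihydro enol 10 (not isolated)
Conditions: H2 (30 bar), catalyst pre-formed from Ru(2-methylallyl)2(cod) (5 mol%), chiral SINpEt·HBF4 (10 mol%, the enantiomer that gives the (5S)-dione) and KOtBu (15 mol%) in hexane at 70 °C, t-AmOH/toluene, 30 °C, stopped at 1 equiv H2; then aq NH4Cl
Reagents that add atoms: none
Why: Proposed new method: the chiral bis(NHC)–ruthenium hydride binds the substrate as a ruthenium phenoxide (η5-oxocyclohexadienyl mode) and delivers one H2 across C5=C6 from a single face of the carbocycle, so the ligand sets C5 as (S) and enol 10 tautomerises to the conjugated C8 ketone, while the tetrasubstituted vinylogous-amide ring and the isolated phenyl ring are not reduced; the closest known reaction types are the partial hydrogenation of 1-naphthols to 1-tetralones and the Ru–NHC and Ru–PhTRAP enantioselective hydrogenation of the carbocycle of quinoxalines and quinolines; the sense of induction is untested, so the ligand antipode is fixed after a first analytical run.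

**Compound list**

1 | 2-amino-4-bromophenol | Nc1cc(Br)ccc1O | starting material
2 | 5-phenylpent-1-ene (pent-4-en-1-ylbenzene) | C=CCCCc1ccccc1 | starting material
3 | 9-(5-phenylpentyl)-9-borabicyclo[3.3.1]nonane | C(CCCCc1ccccc1)B1C2CCCC1CCC2 | intermediate
4 | 2-amino-4-(5-phenylpentyl)phenol | Nc1cc(CCCCCc2ccccc2)ccc1O | intermediate
5 | methyl 2-methoxy-3-oxobutanoate (racemic, configurationally labile) | COC(C(C)=O)C(=O)OC | starting material
6 | methyl (2E)-3-{[2-hydroxy-5-(5-phenylpentyl)phenyl]amino}-2-methoxybut-2-enoate | COC(=O)/C(OC)=C(\Nc1cc(CCCCCc2ccccc2)ccc1O)C | intermediate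
7 | methyl (2E)-2-methoxy-3-{[5-(5-phenylpentyl)-2-(trimethylsilyloxy)phenyl]amino}but-2-enoate | COC(=O)/C(OC)=C(\Nc1cc(CCCCCc2ccccc2)ccc1O[Si](C)(C)C)C | intermediate
8 | 3-methoxy-2-methyl-5-(5-phenylpentyl)-8-(trimethylsilyloxy)quinolin-4(1H)-one | COc1c(C)[nH]c2c(O[Si](C)(C)C)ccc(CCCCCc3ccccc3)c2c1=O | intermediate
9 | 8-hydroxy-3-methoxy-2-methyl-5-(5-phenylpentyl)quinolin-4(1H)-one | COc1c(C)[nH]c2c(O)ccc(CCCCCc3ccccc3)c2c1=O | intermediate
10 | (5S)-8-hydroxy-3-methoxy-2-methyl-5-(5-phenylpentyl)-5,6-dihydroquinolin-4(1H)-one | COc1c(C)[nH]c2c(c1=O)[C@@H](CCCCCc1ccccc1)CC=C2O | intermediate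
11 | (5S)-3-methoxy-2-methyl-5-(5-phenylpentyl)-6,7-dihydroquinoline-4,8(1H,5H)-dione | COc1c(C)[nH]c2c(c1=O)[C@@H](CCCCCc1ccccc1)CCC2=O | target

**Totals**

Total step count: 4. Longest linear sequence: 4 steps (1 → 4 → 6 → 9 → 11).

**Steps most likely to fail, with fallbacks**

Step 4 (enantioselective partial hydrogenation). The risks are low enantioselectivity, over-reduction of the C8 ketone, and catalyst inhibition by the chelating hydroxyquinolone. The fallback sets out from 9 and comes back at 11. Compound 9 is hydrogenated over Pd/C (H2, 5 bar, EtOH, 40 °C), the established phenol-to-ketone mode that leaves the pendant phenyl untouched, to give racemic 3-methoxy-2-methyl-5-(5-phenylpentyl)-6,7-dihydroquinoline-4,8(1H,5H)-dione F1. The enantiomers are then separated by preparative SFC on an amylose carbamate chiral phase. The (S)-enantiomer is 11, and the (R)-enantiomer can be dehydrogenated back to 9 with DDQ and recycled.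

Step 3 (thermal cyclisation with a transient silyl cap). The risks are loss of the TMS group to the liberated methanol, followed by benzoxazole formation or decomposition at 250 °C. The fallback sets out from 6 and comes back at 9. The phenol of 6 is benzylated (BnBr, K2CO3, DMF, rt; the hydrogen-bonded enaminoester N–H is not nucleophilic) to give methyl (2E)-3-{[2-(benzyloxy)-5-(5-phenylpentyl)phenyl]amino}-2-methoxybut-2-enoate F2. This is cyclised in Ph2O at 250 °C to 8-(benzyloxy)-3-methoxy-2-methyl-5-(5-phenylpentyl)quinolin-4(1H)-one F3. Hydrogenolysis (H2, 1 atm, Pd/C, EtOAc/MeOH, rt, stopped after one equivalent) then gives 9.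

Step 1 (B-alkyl Suzuki coupling on the free aminophenol). The risks are slow oxidative addition into the electron-rich bromophenoxide, air oxidation of the aminophenol, and protodeboronation of 3. The fallback sets out from 1 and comes back at 4. Compound 1 undergoes copper-free Sonogashira coupling with commercial 5-phenylpent-1-yne (PdCl2(MeCN)2, XPhos, Cs2CO3, MeCN, 80 °C) to give 2-amino-4-(5-phenylpent-1-yn-1-yl)phenol F4. Hydrogenation of the alkyne (H2, 1 atm, Pd/C, EtOAc, rt) then gives 4.

**Further compounds**

F1 | step 4 | racemic 3-methoxy-2-methyl-5-(5-phenylpentyl)-6,7-dihydroquinoline-4,8(1H,5H)-dione | COc1c(C)[nH]c2c(c1=O)C(CCCCCc1ccccc1)CCC2=O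
F2 | step 3 | methyl (2E)-3-{[2-(benzyloxy)-5-(5-phenylpentyl)phenyl]amino}-2-methoxybut-2-enoate | COC(=O)/C(OC)=C(\Nc1cc(CCCCCc2ccccc2)ccc1OCc1ccccc1)C
F3 | step 3 | 8-(benzyloxy)-3-methoxy-2-methyl-5-(5-phenylpentyl)quinolin-4(1H)-one | COc1c(C)[nH]c2c(OCc3ccccc3)ccc(CCCCCc3ccccc3)c2c1=O
F4 | step 1 | 2-amino-4-(5-phenylpent-1-yn-1-yl)phenol | Nc1cc(C#CCCCc2ccccc2)ccc1O
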